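## Retrosynthetic overview

1. Building blocks: commercial 4-allyl-2,6-dimethoxyphenol 1 gives (E)-propenylphenol 2 by alkene migration; commercial propiophenone 3 gives racemic α-bromoketone 4 by α-bromination.
2. Key disconnection: the C8–O aryl ether bond (C8 = methyl-bearing carbon, C7 = benzylic carbon) of (R)-α-aryloxy ketone 5, cut to 2 + 4. Forming it enantioconvergently sets C8.
3. C7: the benzylic C–H and C–OAc bonds are cut back to the C=O of 5. Felkin–Anh hydride addition gives threo alkoxide 6, which is acetylated in the same flask to target 7.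
4. Rings: none is formed; both benzene rings are bought fully oxygenated.

The pseudo-enantiomer of the step 3 catalyst (made in three known operations from cinchonidine or cinchonine: 9-epi-amination, urea formation, N-benzylation) that gives (R)-5 is chosen by trial.

## Route

Step 1
Reactants: 1 4-allyl-2,6-dimethoxyphenol
Product: 2 (E)-2,6-dimethoxy-4-(prop-1-en-1-yl)phenol
Conditions: RuHCl(CO)(PPh3)3 (1 mol %), toluene, 80 °C
Reagents that add atoms: none
Why: reversible Ru–H insertion/β-hydride elimination (catalytic alkene isomerization) moves the allyl double bond one position into conjugation with the arene and funnels the mixture to the thermodynamically favoured (E)-propenyl isomer (E:Z expected ≥ 95:5, the trace Z isomer being removed by chromatography on AgNO3-doped silica).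

Step 2
Reactants: 3 1-(3,4,5-trimethoxyphenyl)propan-1-one
Product: 4 rac-2-bromo-1-(3,4,5-trimethoxyphenyl)propan-1-one
Conditions: CuBr2 (2.1 equiv), EtOAc/CHCl3 1:1, reflux
Reagents that add atoms: copper dibromide (CuBr2), Br[Cu]Br
Why: CuBr2-mediated electrophilic α-bromination of the enolized aryl ketone is selective for the α-methylene over the acyl-deactivated trimethoxyarene, and the new centre is deliberately left racemic because step 3 is enantioconvergent.

Step 3
Reactants: 4 rac-2-bromo-1-(3,4,5-trimethoxyphenyl)propan-1-one; 2 (E)-2,6-dimethoxy-4-(prop-1-en-1-yl)phenol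
Product: 5 (2R)-2-{2,6-dimethoxy-4-[(E)-prop-1-en-1-yl]phenoxy}-1-(3,4,5-trimethoxyphenyl)propan-1-one
Conditions: N-(3,5-di-tert-butylbenzyl)-9-deoxy-9-epi-9-{3-[3,5-bis(trifluoromethyl)phenyl]ureido}cinchonidinium or -cinchoninium bromide (C43H49BrF6N4O, 10 mol %, pseudo-enantiomer giving the R ketone), powdered K2CO3 (1.5 equiv), toluene, 0 °C, 2 added over 12 h
Reagents that add atoms: none
Why: Proposed new method: an enantioconvergent Williamson etherification run as a dynamic kinetic resolution under bifunctional chiral phase-transfer catalysis — the catalyst's bromide, regenerated at every turnover, racemizes 4 by degenerate SN2 bromide exchange at the activated α-keto carbon; the quaternary ammonium centre carries the aryloxide of 2 into toluene as a tight chiral ion pair (no uncatalysed background, since solid K2CO3 and the potassium phenoxide are insoluble there); the urea N–H bonds hold the carbonyl oxygen of 4 so that only (S)-4 can align its C–Br σ* orbital with the bound aryloxide and is displaced with inversion to (R)-5, while slow addition of 2 keeps substitution slower than racemization; the closest known reaction types are the racemic K2CO3-mediated SN2 etherification of α-bromopropiophenones with 2,6-dimethoxyphenols, chiral-cation-controlled enantioconvergent substitutions of racemic α-bromo ketones by fluoride or azide, and halide-exchange dynamic kinetic resolutions of α-bromo carbonyl compounds.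

Step 4
Reactants: 5 (2R)-2-{2,6-dimethoxy-4-[(E)-prop-1-en-1-yl]phenoxy}-1-(3,4,5-trimethoxyphenyl)propan-1-one
Product: 7 (1R,2R)-2-{2,6-dimethoxy-4-[(E)-prop-1-en-1-yl]phenoxy}-1-(3,4,5-trimethoxyphenyl)propyl acetate, via potassium threo-alkoxide 6 (not isolated)
Conditions: K[HB(s-Bu)3] (K-Selectride, 1.2 equiv), THF, −78 °C; then Ac2O (3 equiv), 4-(dimethylamino)pyridine (0.2 equiv), −78 → 0 °C
Reagents that add atoms: acetic anhydride, CC(=O)OC(C)=O; K[HB(s-Bu)3] (potassium tri-sec-butylborohydride), CCC(C)[BH-](C(C)CC)C(C)CC.[K+] (gives the hydride and the K+ of 6)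
Why: the bulky, non-chelating borohydride adds under polar Felkin–Anh control (aryloxy group anti to the incoming hydride, hydride passing the α-H and not the α-CH3), which turns (R)-5 into the (1R,2R)-threo alkoxide, and 4-(dimethylamino)pyridine-catalysed O-acetylation in the same flask leaves both C–O stereocentres untouched.

## Compound list

1 | 4-allyl-2,6-dimethoxyphenol | C=CCc1cc(OC)c(O)c(OC)c1 | starting material
2 | (E)-2,6-dimethoxy-4-(prop-1-en-1-yl)phenol | C/C=C/c1cc(OC)c(O)c(OC)c1 | intermediate
3 | 1-(3,4,5-trimethoxyphenyl)propan-1-one | CCC(=O)c1cc(OC)c(OC)c(OC)c1 | starting material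
4 | rac-2-bromo-1-(3,4,5-trimethoxyphenyl)propan-1-one | CC(Br)C(=O)c1cc(OC)c(OC)c(OC)c1 | intermediate
5 | (2R)-2-{2,6-dimethoxy-4-[(E)-prop-1-en-1-yl]phenoxy}-1-(3,4,5-trimethoxyphenyl)propan-1-one | C/C=C/c1cc(OC)c(O[C@H](C)C(=O)c2cc(OC)c(OC)c(OC)c2)c(OC)c1 | intermediate
6 | potassium (1R,2R)-2-{2,6-dimethoxy-4-[(E)-prop-1-en-1-yl]phenoxy}-1-(3,4,5-trimethoxyphenyl)propan-1-olate | C/C=C/c1cc(OC)c(O[C@H](C)[C@H]([O-])c2cc(OC)c(OC)c(OC)c2)c(OC)c1.[K+] | intermediate
7 | (1R,2R)-2-{2,6-dimethoxy-4-[(E)-prop-1-en-1-yl]phenoxy}-1-(3,4,5-trimethoxyphenyl)propyl acetate (Compound NP-024268) | C/C=C/c1cc(OC)c(O[C@H](C)[C@H](OC(C)=O)c2cc(OC)c(OC)c(OC)c2)c(OC)c1 | target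

## Step count and risks

Total step count: 4. Longest linear sequence: 3 steps (3 → 4 → 5 → 7, or 1 → 2 → 5 → 7).

**Most likely to fail, in order:**

**Step 3 (the new enantioconvergent etherification).** The C–O bond itself is secure, since the racemic reaction is standard. The risk is low enantiomeric excess: bromide-mediated racemization of 4 may be slower than substitution, the ion pair may discriminate poorly, or 5 may slowly enolize.

Fallback, known chemistry, sets out from 2 and comes back at 5. Mitsunobu etherification of 2 with ethyl (S)-lactate (PPh3, diisopropyl azodicarboxylate, THF, 0 °C to rt) proceeds with inversion to ethyl (2R)-2-{2,6-dimethoxy-4-[(E)-prop-1-en-1-yl]phenoxy}propanoate F1. Me(MeO)NH·HCl with i-PrMgCl (THF, −20 °C) converts this into the Weinreb amide (2R)-2-{2,6-dimethoxy-4-[(E)-prop-1-en-1-yl]phenoxy}-N-methoxy-N-methylpropanamide F2. Commercial 3,4,5-trimethoxyphenylmagnesium bromide (THF, 0 °C) then gives 5, which enters step 4 unchanged.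

**Step 4 (Felkin–Anh reduction with in-flask acetylation).** The risk is an eroded threo:erythro ratio if the potassium ion is chelated between the carbonyl and the ether oxygens, or incomplete trapping of the hindered alkoxide.

Fallback sets out from 5 and comes back at 7. Zn(BH4)2 (Et2O, −20 °C) reduces 5 under chelation control to the erythro alcohol (1S,2R)-2-{2,6-dimethoxy-4-[(E)-prop-1-en-1-yl]phenoxy}-1-(3,4,5-trimethoxyphenyl)propan-1-ol F3. Mitsunobu esterification with acetic acid (PPh3, diisopropyl azodicarboxylate, toluene, 0 °C) inverts C7 and gives 7 directly.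

**Step 2 (α-bromination).** The risk is α,α-dibromination or ring bromination of the electron-rich arene by the HBr/CuBr2 medium.

Fallback sets out from 3 and comes back at 4. Me3SiOTf and Et3N (CH2Cl2, 0 °C) give the silyl enol ether (Z)-trimethyl{[1-(3,4,5-trimethoxyphenyl)prop-1-en-1-yl]oxy}silane F4. N-bromosuccinimide (THF, −78 °C) brominates it cleanly at carbon under neutral conditions to give 4.

## Further compounds

F1 | step 3 | ethyl (2R)-2-{2,6-dimethoxy-4-[(E)-prop-1-en-1-yl]phenoxy}propanoate | C/C=C/c1cc(OC)c(O[C@H](C)C(=O)OCC)c(OC)c1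
F2 | step 3 | (2R)-2-{2,6-dimethoxy-4-[(E)-prop-1-en-1-yl]phenoxy}-N-methoxy-N-methylpropanamide | C/C=C/c1cc(OC)c(O[C@H](C)C(=O)N(C)OC)c(OC)c1
F3 | step 4 | (1S,2R)-2-{2,6-dimethoxy-4-[(E)-prop-1-en-1-yl]phenoxy}-1-(3,4,5-trimethoxyphenyl)propan-1-ol | C/C=C/c1cc(OC)c(O[C@H](C)[C@@H](O)c2cc(OC)c(OC)c(OC)c2)c(OC)c1
F4 | step 2 | (Z)-trimethyl{[1-(3,4,5-trimethoxyphenyl)prop-1-en-1-yl]oxy}silane | C/C=C(\O[Si](C)(C)C)c1cc(OC)c(OC)c(OC)c1
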